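**Strategy**

The route rests on cutting ring C of the flavanone (O1–C2–C3–C4–C4a–C8a) at O1–C2 and C3–C4. This leaves the B-ring styrene as the C2–C3 unit and ring A as a heterodiene O1=C8a–C4a=C4. One acid-catalysed oxa-[4+2] cycloaddition forms both bonds, closes ring C and sets C2 under control of a chiral counter-anion. C4 arrives as a methyl ether, one oxidation level below the ketone. The diene precursor is a salicylaldehyde dimethyl acetal with a free hydroxyl next to C8–H, silyl ethers on O5 and O7, and the geranyl group already at C6. The dienophile is the silylated 3-hydroxy-4,5-dimethoxystyrene.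

Key step: step 8

Abbreviations: TBS = tert-butyldimethylsilyl; geranyl = (2E)-3,7-dimethylocta-2,6-dien-1-yl; IDPi = confined BINOL-derived imidodiphosphorimidate Brønsted acid.

Assumption 1: which catalyst enantiomer leads to (2S) cannot be predicted with confidence; it is to be chosen once a first run shows the sense of induction.

Assumption 2: C4 of 13 and 14 is not controlled; both epimers are carried on and written without a C4 descriptor, since they converge at ketone 15.

**Route**

Step 1
Reactants: 1 phloroglucinol; 2 geraniol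
Product: 3 2-geranylphloroglucinol
Conditions: 1 (3 equiv), BF3·OEt2 (0.3 equiv), 1,4-dioxane, rt, dark; excess 1 removed by aqueous wash
Reagents that add atoms: none
Why: Friedel–Crafts allylation: BF3 ionises the allylic alcohol and the symmetric, strongly nucleophilic arene captures the cation at its primary terminus, which keeps the 2E geometry, while the excess of 1 limits di-geranylation and the mild temperature limits cyclisation of the product to a chroman.

Step 2
Reactants: 3 2-geranylphloroglucinol
Product: 4 1,3,5-tris(TBS-oxy)-2-geranylbenzene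
Conditions: TBSCl (4 equiv), imidazole (8 equiv), DMF, rt → 40 °C
Reagents that add atoms: tert-butyldimethylsilyl chloride, CC(C)(C)[Si](C)(C)Cl
Why: Exhaustive silylation of phenols with TBSCl/imidazole (standard silyl ether formation), the excess reagent and mild warming bringing the two hydroxyls beside the geranyl group to completion.

Step 3
Reactants: 4 1,3,5-tris(TBS-oxy)-2-geranylbenzene
Product: 5 3,5-bis(TBS-oxy)-4-geranylphenol
Conditions: Cs2CO3 (0.3 equiv), DMF/H2O (10:1), 0 °C, stopped at partial conversion; chromatography; recovered 4 recycled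
Reagents that add atoms: none
Why: Base-catalysed hydrolysis of an aryl silyl ether: the ether para to the geranyl group has two ring hydrogens as neighbours and is the most exposed of the three, so it should be cleaved first, and the early stop with recycling of 4 and of the resilylated regioisomeric phenol protects the material balance.

Step 4
Reactants: 5 3,5-bis(TBS-oxy)-4-geranylphenol
Product: 7 2,4-bis(TBS-oxy)-3-geranyl-6-hydroxybenzaldehyde, via hydroxymethylphenol 6 (not isolated)
Conditions: MgCl2 (2 equiv), Et3N (4 equiv), (CH2O)n (6 equiv), THF, 60 °C; cold aq. NH4Cl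
Reagents that add atoms: formaldehyde (as paraformaldehyde), C=O
Why: Magnesium-mediated ortho-formylation of a phenol (Casnati–Skattebøl): the magnesium phenoxide directs formaldehyde to the ortho carbon and a second formaldehyde oxidises the hydroxymethyl intermediate 6 by hydride transfer, and because the two ortho positions are equivalent and the para position is blocked only one aldehyde can form, with the formyl group between the free hydroxyl and a silyl ether.

Step 5
Reactants: 7 2,4-bis(TBS-oxy)-3-geranyl-6-hydroxybenzaldehyde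
Product: 8 3,5-bis(TBS-oxy)-2-(dimethoxymethyl)-4-geranylphenol
Conditions: HC(OMe)3 (10 equiv), PPTS (5 mol %), MeOH, rt; Et3N quench, concentration, filtration through basic alumina; used without chromatography
Reagents that add atoms: trimethyl orthoformate, COC(OC)OC; methanol, CO
Why: Acid-catalysed acetalisation driven by the orthoformate as water scavenger: in methanol the stabilised oxocarbenium ion is trapped by solvent faster than by any arene, PPTS leaves the aryl silyl ethers intact, and the amine quench before concentration keeps the labile acetal from reverting.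

Step 6
Reactants: 9 3-hydroxy-4,5-dimethoxybenzaldehyde
Product: 10 3-(TBS-oxy)-4,5-dimethoxybenzaldehyde
Conditions: TBSCl (1.2 equiv), imidazole (2.5 equiv), DMF, rt
Reagents that add atoms: tert-butyldimethylsilyl chloride, CC(C)(C)[Si](C)(C)Cl
Why: Silylation of a phenol with TBSCl/imidazole; the aldehyde is inert under these conditions.

Step 7
Reactants: 10 3-(TBS-oxy)-4,5-dimethoxybenzaldehyde
Product: 11 3-(TBS-oxy)-4,5-dimethoxystyrene
Conditions: Ph3PCH3Br (1.3 equiv), KOtBu (1.25 equiv), THF, 0 °C; then 10, 0 °C → rt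
Reagents that add atoms: methyltriphenylphosphonium bromide, C[P+](c1ccccc1)(c1ccccc1)c1ccccc1.[Br-]
Why: Wittig methylenation: the unstabilised ylide converts the aryl aldehyde into the terminal alkene, and the slight deficit of base relative to the phosphonium salt protects the aryl silyl ether.

Step 8
Reactants: 8 3,5-bis(TBS-oxy)-2-(dimethoxymethyl)-4-geranylphenol; 11 3-(TBS-oxy)-4,5-dimethoxystyrene
Product: 13 (2S)-5,7-bis(TBS-oxy)-2-[3-(TBS-oxy)-4,5-dimethoxyphenyl]-6-geranyl-4-methoxychromane as both C4 epimers, via ortho-quinone methide 12 (not isolated)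
Conditions: 11 (3 equiv), IDPi acid (5 mol %, as whichever enantiomer delivers (2S)-13), 5 Å MS, toluene, −40 °C, slow addition of 8; Et3N quench at −40 °C
Reagents that add atoms: none
Why: Proposed new method: the acid should ionise the acetal, helped by the ortho hydroxyl, to the O-protonated 4-methoxy ortho-quinone methide 12 held as a contact ion pair in the chiral pocket, and the styrene should add through its CH2 terminus to C4 and through its benzylic carbon to O1 in a concerted but asynchronous inverse-electron-demand [4+2] step; the closest known reaction types are the achiral-acid cycloaddition of salicylaldehyde acetals with styrenes to 4-alkoxyflavans and chiral-acid-catalysed cycloadditions of ortho-quinone methides and oxocarbenium ions, which have not been combined for a simple styrene and a trioxygenated ring A. Ring C closes in an intermolecular hetero-Diels–Alder mode, C3–C4 bonding leading and O1–C2 bonding following within the ion pair (a six-membered closure of the phenol oxygen onto the developing benzylic cation in the stepwise limit). The C2 stereocentre is set by the chiral counter-anion, which must select the enantioface of the styrene at its benzylic carbon, whereas C4 forms as both epimers and may equilibrate by re-ionisation without touching C2. Regioselectivity follows from polarity (nucleophilic CH2 to cationic C4), and the constitution follows from the substrate, because O5 is silylated and only the oxygen next to C8–H can close the ring, so geranyl ends at C6. Chemoselectivity over arylation at C8 of a second molecule, over the geranyl alkenes and over styrene oligomerisation is sought by slow addition of 8 to excess 11 at low temperature, and the sieves remove methanol so that the ion pair is not returned to the acetal.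

Step 9
Reactants: 13 (2S)-5,7-bis(TBS-oxy)-2-[3-(TBS-oxy)-4,5-dimethoxyphenyl]-6-geranyl-4-methoxychromane
Product: 14 (2S)-5,7-bis(TBS-oxy)-2-[3-(TBS-oxy)-4,5-dimethoxyphenyl]-6-geranylchroman-4-ol as both C4 epimers
Conditions: PPTS (0.2 equiv), THF/H2O (4:1), 0.02 M, rt → 40 °C; NaHCO3 work-up; used directly
Reagents that add atoms: water, O
Why: SN1 solvolysis of a benzylic ether: the C4 cation is stabilised through ring A by O1, O5 and O7, so mild aqueous acid should exchange methoxy for hydroxy at C4 only, high dilution and a large excess of water disfavouring elimination to the flav-3-ene and C4–C8 self-condensation, while C2 is not involved and keeps its configuration.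

Step 10
Reactants: 14 (2S)-5,7-bis(TBS-oxy)-2-[3-(TBS-oxy)-4,5-dimethoxyphenyl]-6-geranylchroman-4-ol
Product: 15 (2S)-5,7-bis(TBS-oxy)-2-[3-(TBS-oxy)-4,5-dimethoxyphenyl]-6-geranylchroman-4-one
Conditions: Dess–Martin periodinane (1.5 equiv), pyridine (3 equiv), CH2Cl2, 0 °C → rt
Reagents that add atoms: none
Why: Dess–Martin oxidation of a secondary benzylic alcohol: both C4 epimers give the same ketone, and the buffered, non-basic conditions leave the alkenes, the silyl ethers and the C2 stereocentre untouched.

Step 11
Reactants: 15 (2S)-5,7-bis(TBS-oxy)-2-[3-(TBS-oxy)-4,5-dimethoxyphenyl]-6-geranylchroman-4-one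
Product: 16 (2S)-5,7-dihydroxy-2-(3-hydroxy-4,5-dimethoxyphenyl)-6-geranylchroman-4-one (CNP0228243.1)
Conditions: TBAF (3.6 equiv), AcOH (4 equiv), THF, 0 °C → rt
Reagents that add atoms: none
Why: Fluoride-mediated cleavage of aryl silyl ethers, buffered with acetic acid so that each phenoxide is protonated as it forms, which suppresses the retro-oxa-Michael opening to the chalcone that would racemise C2.

**Compound list**

1 | phloroglucinol (benzene-1,3,5-triol) | Oc1cc(O)cc(O)c1 | starting material
2 | geraniol ((2E)-3,7-dimethylocta-2,6-dien-1-ol) | CC(C)=CCC/C(C)=C/CO | starting material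
3 | 2-geranylphloroglucinol (2-[(2E)-3,7-dimethylocta-2,6-dien-1-yl]benzene-1,3,5-triol) | Oc1cc(O)c(C/C=C(\C)CCC=C(C)C)c(O)c1 | intermediate
4 | 1,3,5-tris(TBS-oxy)-2-geranylbenzene | CC(C)(C)[Si](C)(C)Oc1cc(O[Si](C)(C)C(C)(C)C)c(C/C=C(\C)CCC=C(C)C)c(O[Si](C)(C)C(C)(C)C)c1 | intermediate
5 | 3,5-bis(TBS-oxy)-4-geranylphenol | Oc1cc(O[Si](C)(C)C(C)(C)C)c(C/C=C(\C)CCC=C(C)C)c(O[Si](C)(C)C(C)(C)C)c1 | intermediate
6 | 3,5-bis(TBS-oxy)-4-geranyl-2-(hydroxymethyl)phenol (formed as its magnesium salt, not isolated) | OCc1c(O)cc(O[Si](C)(C)C(C)(C)C)c(C/C=C(\C)CCC=C(C)C)c1O[Si](C)(C)C(C)(C)C | intermediate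
7 | 2,4-bis(TBS-oxy)-3-geranyl-6-hydroxybenzaldehyde | O=Cc1c(O)cc(O[Si](C)(C)C(C)(C)C)c(C/C=C(\C)CCC=C(C)C)c1O[Si](C)(C)C(C)(C)C | intermediate
8 | 3,5-bis(TBS-oxy)-2-(dimethoxymethyl)-4-geranylphenol (ring-A salicylaldehyde dimethyl acetal) | COC(OC)c1c(O)cc(O[Si](C)(C)C(C)(C)C)c(C/C=C(\C)CCC=C(C)C)c1O[Si](C)(C)C(C)(C)C | intermediate
9 | 3-hydroxy-4,5-dimethoxybenzaldehyde | COc1cc(C=O)cc(O)c1OC | starting material
10 | 3-(TBS-oxy)-4,5-dimethoxybenzaldehyde | COc1cc(C=O)cc(O[Si](C)(C)C(C)(C)C)c1OC | intermediate
11 | 3-(TBS-oxy)-4,5-dimethoxystyrene | C=Cc1cc(OC)c(OC)c(O[Si](C)(C)C(C)(C)C)c1 | intermediate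
12 | 3,5-bis(TBS-oxy)-4-geranyl-6-(methoxymethylidene)cyclohexa-2,4-dien-1-one (4-methoxy ortho-quinone methide, reacting as its O-protonated ion pair; not isolated) | COC=C1C(=O)C=C(O[Si](C)(C)C(C)(C)C)C(C/C=C(\C)CCC=C(C)C)=C1O[Si](C)(C)C(C)(C)C | intermediate
13 | (2S)-5,7-bis(TBS-oxy)-2-[3-(TBS-oxy)-4,5-dimethoxyphenyl]-6-geranyl-4-methoxychromane, both C4 epimers | COc1cc([C@@H]2CC(OC)c3c(cc(O[Si](C)(C)C(C)(C)C)c(C/C=C(\C)CCC=C(C)C)c3O[Si](C)(C)C(C)(C)C)O2)cc(O[Si](C)(C)C(C)(C)C)c1OC | intermediate
14 | (2S)-5,7-bis(TBS-oxy)-2-[3-(TBS-oxy)-4,5-dimethoxyphenyl]-6-geranylchroman-4-ol, both C4 epimers | COc1cc([C@@H]2CC(O)c3c(cc(O[Si](C)(C)C(C)(C)C)c(C/C=C(\C)CCC=C(C)C)c3O[Si](C)(C)C(C)(C)C)O2)cc(O[Si](C)(C)C(C)(C)C)c1OC | intermediate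
15 | (2S)-5,7-bis(TBS-oxy)-2-[3-(TBS-oxy)-4,5-dimethoxyphenyl]-6-geranylchroman-4-one | COc1cc([C@@H]2CC(=O)c3c(cc(O[Si](C)(C)C(C)(C)C)c(C/C=C(\C)CCC=C(C)C)c3O[Si](C)(C)C(C)(C)C)O2)cc(O[Si](C)(C)C(C)(C)C)c1OC | intermediate
16 | (2S)-5,7-dihydroxy-2-(3-hydroxy-4,5-dimethoxyphenyl)-6-[(2E)-3,7-dimethylocta-2,6-dien-1-yl]chroman-4-one (CNP0228243.1) | COc1cc([C@@H]2CC(=O)c3c(cc(O)c(C/C=C(\C)CCC=C(C)C)c3O)O2)cc(O)c1OC | target

**Step count**

Total: 11 steps. Longest linear sequence: 9 steps (steps 1–5 and 8–11); the styrene branch (steps 6–7) joins at step 8.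

**Steps most likely to fail**

1. Step 8, the step proposed as a new method. The chiral anion may discriminate poorly between the two faces of the styrene. Alternatively, the long-lived, strongly stabilised cation may be consumed before it cyclo-adds, by arylation at C8 of a second ring-A molecule, by the geranyl alkenes or by cationic oligomerisation of the styrene. The fallback uses known chemistry, sets out from aldehyde 7 with aldehyde 10 as partner, and comes back at ketone 15. Aldehyde 7 would be treated with MeMgBr (THF, −78 °C) to give the secondary benzylic alcohol F1, which Dess–Martin oxidation would turn into the 2'-hydroxyacetophenone F2. Its dilithio derivative (LiHMDS, THF, −78 °C) would add to 10 to give the aldol F3. Elimination and equilibrating oxa-Michael closure in one flask (NaOAc, EtOH, 60 °C) would pass through the 2'-hydroxychalcone F4 to the racemic tris-silyl flavanone F5. Kinetic resolution by Ru(II)–TsDPEN asymmetric transfer hydrogenation (HCO2H/Et3N), with the catalyst enantiomer that reduces the (2R)-ketone to the cis-flavan-4-ol F6, would leave the (2S)-ketone 15, at the cost of half the material.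

2. Step 3. Discrimination between the exposed silyl ether and the two beside the geranyl group may be incomplete, so that the regioisomeric phenol and doubly cleaved material form alongside 5. The fallback sets out from triol 3 and comes back at phenol 5, protecting in the opposite order so that the selective event is an acylation at the least hindered oxygen. Pivaloyl chloride (1 equiv, pyridine, CH2Cl2, −20 °C) would give the mono-pivalate F7. TBSOTf/2,6-lutidine would silylate the two remaining hydroxyls to give the bis-silyl pivalate F8. DIBAL-H (CH2Cl2, −78 °C) would then remove the pivalate without touching the aryl silyl ethers and give 5.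

3. Step 4. The hot, basic magnesium medium may strip or shift silyl groups, in particular the one that ends para to the new formyl group, or conversion may stall at the crowded position. The fallback sets out from phenol 5 and comes back at aldehyde 7, replacing the phenoxide-directed reaction by an electrophilic one. Vilsmeier–Haack formylation (POCl3, DMF, MeCN, 0 °C) would give the aryl iminium chloride F9, which aqueous NaOAc would hydrolyse to 7. Regiochemistry needs no directing effect here, because the only two free ring positions of 5 are equivalent.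

**Further compounds**

F1 | step 8 | 1-[2,4-bis(TBS-oxy)-3-geranyl-6-hydroxyphenyl]ethanol (racemic) | CC(O)c1c(O)cc(O[Si](C)(C)C(C)(C)C)c(C/C=C(\C)CCC=C(C)C)c1O[Si](C)(C)C(C)(C)C
F2 | step 8 | 1-[2,4-bis(TBS-oxy)-3-geranyl-6-hydroxyphenyl]ethanone | CC(=O)c1c(O)cc(O[Si](C)(C)C(C)(C)C)c(C/C=C(\C)CCC=C(C)C)c1O[Si](C)(C)C(C)(C)C
F3 | step 8 | 1-[2,4-bis(TBS-oxy)-3-geranyl-6-hydroxyphenyl]-3-hydroxy-3-[3-(TBS-oxy)-4,5-dimethoxyphenyl]propan-1-one (racemic aldol) | COc1cc(C(O)CC(=O)c2c(O)cc(O[Si](C)(C)C(C)(C)C)c(C/C=C(\C)CCC=C(C)C)c2O[Si](C)(C)C(C)(C)C)cc(O[Si](C)(C)C(C)(C)C)c1OC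
F4 | step 8 | (E)-1-[2,4-bis(TBS-oxy)-3-geranyl-6-hydroxyphenyl]-3-[3-(TBS-oxy)-4,5-dimethoxyphenyl]prop-2-en-1-one (2'-hydroxychalcone) | COc1cc(/C=C/C(=O)c2c(O)cc(O[Si](C)(C)C(C)(C)C)c(C/C=C(\C)CCC=C(C)C)c2O[Si](C)(C)C(C)(C)C)cc(O[Si](C)(C)C(C)(C)C)c1OC
F5 | step 8 | racemic 5,7-bis(TBS-oxy)-2-[3-(TBS-oxy)-4,5-dimethoxyphenyl]-6-geranylchroman-4-one | COc1cc(C2CC(=O)c3c(cc(O[Si](C)(C)C(C)(C)C)c(C/C=C(\C)CCC=C(C)C)c3O[Si](C)(C)C(C)(C)C)O2)cc(O[Si](C)(C)C(C)(C)C)c1OC
F6 | step 8 | (2R,4R)-cis-5,7-bis(TBS-oxy)-2-[3-(TBS-oxy)-4,5-dimethoxyphenyl]-6-geranylchroman-4-ol | COc1cc([C@H]2C[C@@H](O)c3c(cc(O[Si](C)(C)C(C)(C)C)c(C/C=C(\C)CCC=C(C)C)c3O[Si](C)(C)C(C)(C)C)O2)cc(O[Si](C)(C)C(C)(C)C)c1OC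
F7 | step 3 | 4-geranyl-3,5-dihydroxyphenyl pivalate | CC(C)(C)C(=O)Oc1cc(O)c(C/C=C(\C)CCC=C(C)C)c(O)c1
F8 | step 3 | 3,5-bis(TBS-oxy)-4-geranylphenyl pivalate | CC(C)(C)C(=O)Oc1cc(O[Si](C)(C)C(C)(C)C)c(C/C=C(\C)CCC=C(C)C)c(O[Si](C)(C)C(C)(C)C)c1
F9 | step 4 | N-{[2,4-bis(TBS-oxy)-3-geranyl-6-hydroxyphenyl]methylidene}-N-methylmethanaminium chloride | C[N+](C)=Cc1c(O)cc(O[Si](C)(C)C(C)(C)C)c(C/C=C(\C)CCC=C(C)C)c1O[Si](C)(C)C(C)(C)C.[Cl-]
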